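(The runs were computed for an exercise; scatter was added.)

- The question is how high target climbs in this flask within 10 d, and when, so I count what the reagent returns as target.

| flask | starting material | reagent | precatalyst | remark | time |
|---|---|---|---|---|---|
| beta | 2 M | 1.1 M (fed, over 30 min) | 400 mM | run made earlier; the fed solution adds 0.10 times the starting volume |  |
| flask | 2.0 M | 2.10 M (fed, over 30 min) | 400 mM | the fed solution adds 0.10 times the starting volume | 10 d |

beta run (percent of the starting material charged)

| time / d | target / % | starting material / % |
|---|---|---|
| 0.250 | 0.3 | 67.4 |
| 0.417 | 3.6 | 38.7 |
| 0.833 | 23.1 | 5.1 |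
| 1.67 | 40.3 | 0.6 |
| 3.00 | 41.4 | 0 |

(standard deviation of a reading: 1 percentage point)

- amounts are per litre of the starting volume; all of the dose is in the solution fed
- what was read earlier has a scatter of 1 percentage point, one standard deviation

* time up to 10 d at which target stands highest
* the amount of target, in percent of the starting material charged, at that time

- In beta, starting material is down to 0.6% at 1.67 d, while target moves only from 40.3% to 41.4% by 3.00 d, so I read that last value as its plateau.
- Beta charged 0.550 equivalents of reagent, so the reagent return is 0.753: target formed per reagent charged.
- This flask charges 1.05 equivalents, so the same return gives 79.0% of the starting material as target.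
- Beta's steepest climb as read, between 0.417 d and 0.833 d, is 0.469 d⁻¹ in fractions of the charge; held steady from 3.6% at 0.417 d, that rate reaches my figure at 2.03 d, which I take as my estimate of the peak time in this flask.
- The weak link is the return itself, because it assumes that the unreturned quarter of the reagent scales with the charge.
- A fixed loss of 0.136 equivalents would give 91.4% instead; beta shows one reagent charge and cannot choose, so I commit to the lower 79.0%.
- The forecast gives 75% (range 45% to 90%) at 3 d (range 1.5 d to 10 d), on the ground “This looks reagent-limited”; my yield is higher and my time earlier.
- The flask peaks at 70.7% at 2.32 d. At that time, over-reaction product stands at 12.8% of the starting material, and 20.6% of the reagent's own charge remains. The flask's reagent return at its peak is 0.673, lower than beta's 0.753.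

    starting material + free catalyst → free catalyst + open intermediate (k = 2.90 × 10⁻⁴ M⁻¹ s⁻¹)
    free catalyst + open intermediate ⇌ catalyst intermediate (K = 0.300 M⁻¹, k = 0.00310 M⁻¹ s⁻¹)
    reagent + catalyst intermediate → free catalyst + target (k = 2.00 × 10⁻⁴ M⁻¹ s⁻¹)
    precatalyst → free catalyst (k = 2.00 × 10⁻⁵ s⁻¹)
    free catalyst + target → free catalyst + over-reaction product (k = 5.00 × 10⁻⁶ M⁻¹ s⁻¹)

- The neighbour flask with 0.53 M of reagent has 0.265 equivalents, so the return gives 20.0% of target. The computed best in that neighbour flask is 22.0%; at its end, 0% of the reagent is left and 68.1% of the starting material stands as open intermediate.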